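Set the summer flask beside the midnight flask. It holds 4.00 times the free base, and you want to know what that buys.

in all of them: electrophile 0.020 M; nucleophile 0.0210 M; protic impurity 10.0 mM; time 5.0 h
- midnight: free base 0.0300 M
- spring: free base 0.0600 M
- summer: free base 0.120 M

    electrophile + nucleophile → acid set free + product (k1 = 0.022 M⁻¹ s⁻¹)
    nucleophile + acid set free ⇌ protonated nucleophile, settled at all times (K2 = 1.1 × 10⁵ M⁻¹)
    acid set free + free base ⇌ salt of the base (K3 = 92 M⁻¹, k3 = 0.16 M⁻¹ s⁻¹)
    electrophile + protic impurity → quenched substrate (k4 = 0.0084 M⁻¹ s⁻¹)
    crystals ⇌ product, rate k5*(cs5 - [product]) while solid is left; crystals form when [product] > cs5 (cs5 = 0.29 mM, k5 = 7.7 × 10⁻⁴ s⁻¹)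

- for product the crystals are counted in
- as a solid, counted per litre of solution: crystals
- run time (midnight): 5.0 h

- part of the electrophile that has reacted at the end, midnight
- part of the electrophile that has reacted at the end, spring
- part of the electrophile that has reacted at the end, summer
- what raising the concentration of free base from its lowest to its highest value here does to the part of the electrophile that has reacted (changes below 5 percentage points count as none) (no change / it falls / it rises)

The free base looks like the taker of the acid, but the nucleophile competes for it. At the start of midnight, the nucleophile's binding constant times c(nucleophile) is 2300, against 2.8 for the base. Summer's base lifts its figure to 11.0, still far less. So at the start each acid set free takes a second nucleophile. I therefore count the nucleophile, the limiting reagent for product, at half its charge.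

By this reckoning 9.50 mM of electrophile stays unserved: the remainder, the charge of electrophile less half the charge of nucleophile.

With the other concentrations as charged, the electrophile's half-life in midnight is 0.42 h by the nucleophile's step alone, shorter than the 2.3 h by the quench alone. So I hand the remainder R to the protic impurity from the start. The two fall one to one. With D the charge of impurity less R, and k the quench constant, electrophile left = R·D / (c(protic impurity)·exp(k·D·t) − R).

On my reckoning that leaves 3.70 mM, so 81.5% has reacted. The base does not enter this expression, so I expect no change. The electrophile stands above R early on, so my figure should read low.

The forecast gave 83.8%, 84.3% and 85%, no change, holding that “about half the nucleophile is lost to protonation whatever the base level”.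

The simulation gives 84.0%, 84.4% and 85.1%, a change of 1.1 percentage points: no change.

My figure lies 2.5 points below midnight. Midnight's product, crystals counted, stands at 53.5% after 5.00 h, beside the 52.5% that the remainder leaves to the nucleophile. Now take a neighbour, spring with 0.0053 M of nucleophile. Its remainder is 17.4 mM, more than the impurity charged. The same expression leaves 9.07 mM, so I reckon 54.6% reacted. That neighbour gives 57.0%.

(The constants were set for the occasion; the run is a simulation.)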